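The red flask is charged with 0.050 M of substrate, and I count intermediate A as a percentage of that charge.

| flask | substrate | remark | time |
|---|---|---|---|
| red | 0.050 M | the very flask that is asked about, followed so far |  |
| teal | 0.034 M | run made earlier |  |
| flask | 0.050 M |  | 15 d |

| run | time / d | intermediate A / % | target / % |
|---|---|---|---|
| red | 0.0556 | 43.4 | 0 |
| red | 0.104 | 60.7 | 1.6 |
| red | 0.250 | 71.0 | 7.2 |
| red | 0.500 | 57.9 | 21.5 |
| red | 1.04 | 31.7 | 53.7 |
| red | 2.00 | 12.1 | 83.2 |
| red | 5.00 | 1.2 | 98.9 |
| teal | 0.104 | 61.8 | 1.3 |
| teal | 0.208 | 72.0 | 4.5 |
| teal | 0.500 | 54.8 | 21.1 |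
| teal | 1.04 | 33.4 | 52.0 |
| teal | 2.50 | 6.4 | 90.2 |
| teal | 5.00 | 0 | 99.7 |
| teal | 10.0 | 1.0 | 99.3 |

(each reading ± 1 percentage point)

1. time, not beyond 15 d, at which the flask holds most intermediate A
2. the amount of intermediate A, in percent of the substrate charged, at that time

- a reading or a percentage of target counts all its forms, free or not

Two numbers in the red run don't seem to fit. Intermediate A falls from 57.9% at 0.500 d to 12.1% at 2.00 d, a slow constant of 1.04 d⁻¹. Run back to time zero, that line points to an intercept of 97.6%. Yet no red reading passes 71.0%, which is less than the intercept.

I treat the making and loss of intermediate A as consecutive first-order steps and integrate the rate in closed form: the amount is the intercept times the slow exponential minus the intercept times the fast one. The first red reading, 43.4% at 0.0556 d, gives a fast constant of 12.5 d⁻¹, far above the slow one. The slope vanishes at ln(fast/slow)/(fast − slow), which is 0.217 d. By then the slow term stands at 77.9%, and the fast term still takes off 6.48%. That clears the puzzle and gives my peak height, read from the red readings with their scatter, the slow term less the fast term at that time: 71.3%.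

The forecast says 0.21 d (0.17 d to 0.25 d) and 72.5% (70.5% to 74.5%), holding that “concentration hardly matters and the teal points can guide the red flask”. Its amount is higher than mine.

The red flask peaks at 0.214 d with 70.6%, inside both forecast ranges.

    substrate ⇌ intermediate A (K = 8.50, k = 0.00780 min⁻¹)
    intermediate A → intermediate B (k = 8.30 × 10⁻⁴ min⁻¹)
    intermediate B → target (k = 0.00330 min⁻¹)
    crystals ⇌ target, rate k4*(cs4 - [target]) while solid is left; crystals form when [target] > cs4 (solubility = 23.0 mM, k = 0.0500 min⁻¹)

Crystals stand at 0% at 0.214 d, and their falling out changes the peak by nothing. My peak height of 71.3%, a percentage of the charge read from the red run, stands beside 70.6% in the neighbour flask with 0.085 M of substrate.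

The data stem from a simulated flask for an exercise; the scatter is artificial.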